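**Retrosynthetic overview**
1. Target 21 (ring B = quinone C1–C4 with C4a/C8a; ring A = C4a, C5–C8, C8a; chain C1'–C4' on C6): the C8–OH is unmasked last from aryl acetate 20, the ring B quinone comes from its dimethyl ether 19, and the C1' ester and C8 acetate go back to naphthol carbamate 15.
2. Feature used: ring A carries OMe on C5 next to the chain-bearing C6, H on C7 and a free OH on C8, which is the pattern of a 3-substituted 4-methoxy-1-naphthol. Bond C8–C8a, and with it ring A, is therefore disconnected to the 4-aryl-4-methoxycyclobutenone 12.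
3. 12 is cut at C6–C1' (1,2-addition of the (−)-sparteine-lithiated homoprenyl carbamate, which sets C1' as R, then enone transposition) and at C5–C4a (aryllithium addition and O-methylation on semisquarate 3, made from diisopropyl squarate 1).
4. Ring order: the four-membered ring and the benzene ring (future ring B) are purchased; ring A is the only ring formed (step 6).

Key step: step 6

Remark: locants C1–C8a and C1'–C4' are those of the target (quinone carbonyls C1 and C4, OMe on C5, chain on C6, OH on C8); intermediates are named with their own ring numbering, and (−)-sparteine is taken as a purchasable reagent that is recovered on acidic work-up.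

**Step 1**
Reactants: 1 diisopropyl squarate
Product: 2 4-hydroxy-2,3-diisopropoxycyclobut-2-en-1-one (racemic)
Conditions: LiAlH(OtBu)3, THF, −78 → 0 °C; H2O quench
Reagents that add atoms: none
Why: Nucleophilic 1,2-reduction in which the bulky, mild hydride adds once to one of the two equivalent carbonyl groups of the squarate and stops at the hydroxycyclobutenone; the carbinol centre is racemic and is lost in step 2.

**Step 2**
Reactants: 2 4-hydroxy-2,3-diisopropoxycyclobut-2-en-1-one
Product: 3 3-isopropoxycyclobut-3-ene-1,2-dione
Conditions: conc. aq HCl (cat.), CH2Cl2, rt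
Reagents that add atoms: water, O
Why: Acid-induced hydrolytic transposition in which ionisation of the allylic hydroxyl gives a cation stabilised by the C2 isopropoxy group, water adds at C2 and isopropanol is lost, leaving the 1,2-dione with one vinyl hydrogen.

**Step 3**
Reactants: 4 2-bromo-1,4-dimethoxybenzene; 3 3-isopropoxycyclobut-3-ene-1,2-dione
Product: 7 4-(2,5-dimethoxyphenyl)-3-isopropoxy-4-methoxycyclobut-2-en-1-one (racemic), via 2,5-dimethoxyphenyllithium 5 (not isolated), via lithium 1-(2,5-dimethoxyphenyl)-2-isopropoxy-4-oxocyclobut-2-en-1-olate 6 (not isolated)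
Conditions: 4, n-BuLi, THF, −78 °C; added to 3, THF, −78 °C; then MeOTf, −78 → 0 °C
Reagents that add atoms: methyl trifluoromethanesulfonate, COS(=O)(=O)C(F)(F)F
Why: Bromine–lithium exchange, then 1,2-addition of the aryllithium to the more electrophilic carbonyl of 3 (the one next to the isopropoxy-bearing carbon, outside the vinylogous ester) and in situ O-methylation of the tertiary alkoxide; the quaternary carbon formed is racemic and becomes sp2 in step 6.

**Step 4**
Reactants: 8 4-methylpent-3-en-1-ol
Product: 9 4-methylpent-3-en-1-yl N,N-diisopropylcarbamate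
Conditions: NaH, THF, 0 °C; ClC(O)N(iPr)2, reflux
Reagents that add atoms: N,N-diisopropylcarbamoyl chloride, CC(C)N(C(C)C)C(=O)Cl
Why: O-carbamoylation of the sodium alkoxide (nucleophilic acyl substitution) installs the directing group needed for the Hoppe lithiation.

**Step 5**
Reactants: 9 4-methylpent-3-en-1-yl N,N-diisopropylcarbamate; 7 4-(2,5-dimethoxyphenyl)-3-isopropoxy-4-methoxycyclobut-2-en-1-one
Product: 12 4-(2,5-dimethoxyphenyl)-3-[(1R)-1-(diisopropylcarbamoyloxy)-4-methylpent-3-enyl]-4-methoxycyclobut-2-en-1-one (both epimers at ring C4), via (1S)-1-lithio-4-methylpent-3-enyl N,N-diisopropylcarbamate 10 (not isolated), via carbinol adduct 11 (not isolated)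
Conditions: 9 (1.5 equiv), s-BuLi, (−)-sparteine, Et2O, −78 °C; 7, −78 °C; then 1 M aq HCl, THF, −78 °C → rt
Reagents that add atoms: water, O
Why: Hoppe asymmetric deprotonation removes the pro-S hydrogen next to the carbamate oxygen to give the configurationally stable (S)-lithio species 10, which adds 1,2 to the vinylogous ester carbonyl of 7 with retention and so sets C1' as (R), and the acidic quench ionises the tertiary allylic alcohol of 11, water captures the isopropoxy-stabilised cation and isopropanol is lost (1,3-carbonyl transposition); ring carbon C4 stays a mixture, which is of no consequence.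

**Step 6**
Reactants: 12 4-(2,5-dimethoxyphenyl)-3-[(1R)-1-(diisopropylcarbamoyloxy)-4-methylpent-3-enyl]-4-methoxycyclobut-2-en-1-one
Product: 15 3-[(1R)-1-(diisopropylcarbamoyloxy)-4-methylpent-3-enyl]-4,5,8-trimethoxynaphthalen-1-ol, via aryl vinylketene 13 (not isolated), via 8aH-naphthalen-1-one tautomer 14 (not isolated)
Conditions: PhMe (degassed, dilute), 110 °C, Ar
Reagents that add atoms: none
Why: Heating opens the cyclobutenone by conrotatory 4π cleavage of its C1–C4 bond to vinylketene 13, with the methoxy group rotated outward and the aryl group inward; a 6π electrocyclisation then joins the ketene carbon (future C8) to the one free ortho carbon of the aryl group (future C8a) to give dienone 14, and enolisation aromatises it to naphthol 15. This is the Moore rearrangement of 4-aryl-4-alkoxycyclobutenones to 4-alkoxy-1-naphthols, here applied to a new substrate. Ring A is closed by a thermal disrotatory 6π closure onto the arene, forming the single bond C8–C8a. The only new stereocentre (C8a–H of 14) is transient and erased on tautomerisation, whereas C1' lies outside the pericyclic array and has no ionisable or acidic bond under neutral thermolysis, so its (R) configuration is carried through. The step needs torquoselectivity and site selectivity: the donor methoxy group on ring carbon C4 prefers outward rotation (the unproductive rotamer can only revert to 12), and the ortho methoxy group of the 2,5-dimethoxyphenyl ring leaves a single ortho C–H for closure. Both C4 epimers converge because C4 becomes sp2; the ketene oxygen ends as the free C8–OH and the C4 methoxy as C5–OMe, so the two ring A oxygens are told apart without a selective step.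

**Step 7**
Reactants: 15 3-[(1R)-1-(diisopropylcarbamoyloxy)-4-methylpent-3-enyl]-4,5,8-trimethoxynaphthalen-1-ol
Product: 16 3-[(1R)-1-hydroxy-4-methylpent-3-enyl]-4,5,8-trimethoxynaphthalen-1-ol
Conditions: LiAlH4, THF, reflux; H2O quench under Ar, used at once
Reagents that add atoms: none
Why: Reductive cleavage of the carbamate, in which hydride attacks the carbamoyl carbonyl, the secondary alkoxide is expelled and the formamide is reduced on to the amine; the C1'–O bond is not broken, so the (R) configuration is kept, and the naphthoxide and aryl ethers are inert.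

**Step 8**
Reactants: 16 3-[(1R)-1-hydroxy-4-methylpent-3-enyl]-4,5,8-trimethoxynaphthalen-1-ol
Product: 17 3-[(1R)-1-hydroxy-4-methylpent-3-enyl]-4,5,8-trimethoxynaphthalen-1-yl acetate
Conditions: Ac2O (1.05 equiv), Et3N, CH2Cl2, 0 °C
Reagents that add atoms: acetic anhydride, CC(=O)OC(C)=O
Why: Chemoselective O-acylation, in which the much more acidic naphthol reacts as its triethylammonium naphthoxide with one equivalent of anhydride and no acyl-transfer catalyst, leaving the hindered secondary benzylic alcohol free.

**Step 9**
Reactants: 17 3-[(1R)-1-hydroxy-4-methylpent-3-enyl]-4,5,8-trimethoxynaphthalen-1-yl acetate; 18 3-methylbut-2-enoic acid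
Product: 19 (1R)-1-(4-acetoxy-1,5,8-trimethoxynaphthalen-2-yl)-4-methylpent-3-enyl 3-methylbut-2-enoate
Conditions: DCC, DMAP (cat.), CH2Cl2, 0 °C → rt
Reagents that add atoms: none
Why: Steglich esterification acylates the only free hydroxyl, with retention at C1' because the C1'–O bond is not broken.

**Step 10**
Reactants: 19 (1R)-1-(4-acetoxy-1,5,8-trimethoxynaphthalen-2-yl)-4-methylpent-3-enyl 3-methylbut-2-enoate
Product: 20 (1R)-1-(4-acetoxy-1-methoxy-5,8-dioxo-5,8-dihydronaphthalen-2-yl)-4-methylpent-3-enyl 3-methylbut-2-enoate
Conditions: (NH4)2Ce(NO3)6, MeCN/H2O, 0 °C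
Reagents that add atoms: water, O
Why: Oxidative demethylation, in which two-electron oxidation of the para-dimethoxy ring B with attack of water gives the quinone, while the electron-withdrawing acetate on the C8 oxygen makes ring A the less oxidisable ring and the esterified C1' oxygen cannot cyclise onto the side-chain alkene.

**Step 11**
Reactants: 20 (1R)-1-(4-acetoxy-1-methoxy-5,8-dioxo-5,8-dihydronaphthalen-2-yl)-4-methylpent-3-enyl 3-methylbut-2-enoate
Product: 21 (1R)-1-(4-hydroxy-1-methoxy-5,8-dioxo-5,8-dihydronaphthalen-2-yl)-4-methylpent-3-enyl 3-methylbut-2-enoate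
Conditions: NH4OAc, MeOH, rt
Reagents that add atoms: none
Why: Chemoselective methanolysis of an aryl acetate under near-neutral conditions, in which the acetate is activated by the peri quinone carbonyl (a good naphthoxide leaving group) whereas the alkyl 3-methylbut-2-enoate is a hindered, conjugated and far less electrophilic ester.

**Compound list**
1 | diisopropyl squarate (3,4-diisopropoxycyclobut-3-ene-1,2-dione) | CC(C)OC1=C(OC(C)C)C(=O)C1=O | starting material
2 | 4-hydroxy-2,3-diisopropoxycyclobut-2-en-1-one (racemic) | CC(C)OC1=C(OC(C)C)C(O)C1=O | intermediate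
3 | 3-isopropoxycyclobut-3-ene-1,2-dione | CC(C)OC1=CC(=O)C1=O | intermediate
4 | 2-bromo-1,4-dimethoxybenzene | COc1ccc(OC)c(Br)c1 | starting material
5 | 2,5-dimethoxyphenyllithium | [Li]c1cc(OC)ccc1OC | intermediate
6 | lithium 1-(2,5-dimethoxyphenyl)-2-isopropoxy-4-oxocyclobut-2-en-1-olate (racemic) | [Li+].[O-]C1(c2cc(OC)ccc2OC)C(OC(C)C)=CC1=O | intermediate
7 | 4-(2,5-dimethoxyphenyl)-3-isopropoxy-4-methoxycyclobut-2-en-1-one (racemic) | COc1ccc(OC)c(c1)C1(OC)C(OC(C)C)=CC1=O | intermediate
8 | 4-methylpent-3-en-1-ol | CC(C)=CCCO | starting material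
9 | 4-methylpent-3-en-1-yl N,N-diisopropylcarbamate | CC(C)=CCCOC(=O)N(C(C)C)C(C)C | intermediate
10 | (1S)-1-lithio-4-methylpent-3-enyl N,N-diisopropylcarbamate, as its (−)-sparteine complex (ligand not drawn) | [Li][C@@H](CC=C(C)C)OC(=O)N(C(C)C)C(C)C | intermediate
11 | (1R)-1-[4-(2,5-dimethoxyphenyl)-1-hydroxy-3-isopropoxy-4-methoxycyclobut-2-en-1-yl]-4-methylpent-3-enyl N,N-diisopropylcarbamate (mixture at ring C1 and C4) | COc1ccc(OC)c(c1)C1(OC)C(OC(C)C)=CC1(O)[C@@H](CC=C(C)C)OC(=O)N(C(C)C)C(C)C | intermediate
12 | 4-(2,5-dimethoxyphenyl)-3-[(1R)-1-(diisopropylcarbamoyloxy)-4-methylpent-3-enyl]-4-methoxycyclobut-2-en-1-one (both epimers at ring C4) | COc1ccc(OC)c(c1)C1(OC)C(=CC1=O)[C@@H](CC=C(C)C)OC(=O)N(C(C)C)C(C)C | intermediate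
13 | 4-(2,5-dimethoxyphenyl)-3-[(1R)-1-(diisopropylcarbamoyloxy)-4-methylpent-3-enyl]-4-methoxybuta-1,3-dien-1-one (aryl cis to the ketenyl carbon) | O=C=C/C(=C(/OC)c1cc(OC)ccc1OC)[C@@H](CC=C(C)C)OC(=O)N(C(C)C)C(C)C | intermediate
14 | 3-[(1R)-1-(diisopropylcarbamoyloxy)-4-methylpent-3-enyl]-4,5,8-trimethoxy-8aH-naphthalen-1-one (either configuration at C8a) | O=C1C=C([C@@H](CC=C(C)C)OC(=O)N(C(C)C)C(C)C)C(OC)=C2C(OC)=CC=C(OC)C12 | intermediate
15 | 3-[(1R)-1-(diisopropylcarbamoyloxy)-4-methylpent-3-enyl]-4,5,8-trimethoxynaphthalen-1-ol | COc1ccc(OC)c2c(OC)c([C@@H](CC=C(C)C)OC(=O)N(C(C)C)C(C)C)cc(O)c12 | intermediate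
16 | 3-[(1R)-1-hydroxy-4-methylpent-3-enyl]-4,5,8-trimethoxynaphthalen-1-ol | COc1ccc(OC)c2c(OC)c([C@@H](CC=C(C)C)O)cc(O)c12 | intermediate
17 | 3-[(1R)-1-hydroxy-4-methylpent-3-enyl]-4,5,8-trimethoxynaphthalen-1-yl acetate | COc1ccc(OC)c2c(OC)c([C@@H](CC=C(C)C)O)cc(OC(C)=O)c12 | intermediate
18 | 3-methylbut-2-enoic acid | CC(C)=CC(=O)O | starting material
19 | (1R)-1-(4-acetoxy-1,5,8-trimethoxynaphthalen-2-yl)-4-methylpent-3-enyl 3-methylbut-2-enoate | COc1ccc(OC)c2c(OC)c([C@@H](CC=C(C)C)OC(=O)C=C(C)C)cc(OC(C)=O)c12 | intermediate
20 | (1R)-1-(4-acetoxy-1-methoxy-5,8-dioxo-5,8-dihydronaphthalen-2-yl)-4-methylpent-3-enyl 3-methylbut-2-enoate | COc1c([C@@H](CC=C(C)C)OC(=O)C=C(C)C)cc(OC(C)=O)c2c1C(=O)C=CC2=O | intermediate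
21 | (1R)-1-(4-hydroxy-1-methoxy-5,8-dioxo-5,8-dihydronaphthalen-2-yl)-4-methylpent-3-enyl 3-methylbut-2-enoate | COc1c([C@@H](CC=C(C)C)OC(=O)C=C(C)C)cc(O)c2c1C(=O)C=CC2=O | target

**Step count**
Total steps: 11. Longest linear sequence: 10 steps (steps 1, 2, 3, 5, 6, 7, 8, 9, 10, 11, from 1); step 4 is a one-step side branch.

**Steps most likely to fail**

Step 5. The bulky, sparteine-bound secondary organolithium may add slowly to the carbonyl flanked by the quaternary ring carbon. Conversion may then need warming or a smaller diamine such as TMEDA, and the configuration at C1' erodes. The fallback accepts whatever enantiomeric purity results and resets the stereocentre late by reagent control. It sets out from 17 of insufficient enantiomeric purity. The benzylic alcohol is oxidised with MnO2 in CH2Cl2 to the aryl ketone 4,5,8-trimethoxy-3-(4-methylpent-3-enoyl)naphthalen-1-yl acetate F1. F1 is reduced with (+)-Ipc2BCl in THF at −25 °C, with acetaldehyde work-up to spare the aryl acetate. The large aryl and small CH2 groups should be differentiated to give the (R)-alcohol, and the sequence comes back to the route at 17.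

Step 6. The 6π closure builds a peri methoxy/methoxy contact and may be slow enough for the aldoketene to be consumed otherwise. The free, electron-rich naphthol may also couple oxidatively at its unsubstituted carbon next to the hydroxyl (C7) while hot or on isolation. The fallback turns the ring expansion into an acylative cascade so that the naphthol is never present as such. It sets out from 12, which is heated in degassed toluene containing Ac2O and pyridine, with DMAP added after cooling. The naphthol should be acetylated as it forms, giving 3-[(1R)-1-(diisopropylcarbamoyloxy)-4-methylpent-3-enyl]-4,5,8-trimethoxynaphthalen-1-yl acetate F2. LiAlH4 in THF at reflux then removes acetate and carbamate together, and the sequence comes back to the route at 16.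

Step 11. The nucleophilic medium may attack the quinone at C2/C3, or the acetate cleavage may have to be forced until the C1' ester is also lost or scrambled. The fallback reorders the endgame so that no ester has to survive a deacylation and the last step is a neutral esterification. It sets out from 17, which is oxidised first with (NH4)2Ce(NO3)6 in MeCN/H2O at 0 °C with short contact time (to limit acid-induced cyclisation of the free C1' hydroxyl onto the alkene). This should give 3-[(1R)-1-hydroxy-4-methylpent-3-enyl]-4-methoxy-5,8-dioxo-5,8-dihydronaphthalen-1-yl acetate F3. The peri-activated acetate is removed with NaHCO3 in MeOH/H2O at 0 °C to give 8-hydroxy-6-[(1R)-1-hydroxy-4-methylpent-3-enyl]-5-methoxynaphthalene-1,4-dione F4. F4 is esterified with 18, DCC and catalytic DMAP. The C8 hydroxyl is chelated to the quinone carbonyl and should stay unacylated, so the sequence comes back to the route at 21.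

**Further compounds**
F1 | step 5 | 4,5,8-trimethoxy-3-(4-methylpent-3-enoyl)naphthalen-1-yl acetate | COc1ccc(OC)c2c(OC)c(C(=O)CC=C(C)C)cc(OC(C)=O)c12
F2 | step 6 | 3-[(1R)-1-(diisopropylcarbamoyloxy)-4-methylpent-3-enyl]-4,5,8-trimethoxynaphthalen-1-yl acetate | COc1ccc(OC)c2c(OC)c([C@@H](CC=C(C)C)OC(=O)N(C(C)C)C(C)C)cc(OC(C)=O)c12
F3 | step 11 | 3-[(1R)-1-hydroxy-4-methylpent-3-enyl]-4-methoxy-5,8-dioxo-5,8-dihydronaphthalen-1-yl acetate | COc1c([C@@H](CC=C(C)C)O)cc(OC(C)=O)c2c1C(=O)C=CC2=O
F4 | step 11 | 8-hydroxy-6-[(1R)-1-hydroxy-4-methylpent-3-enyl]-5-methoxynaphthalene-1,4-dione | COc1c([C@@H](CC=C(C)C)O)cc(O)c2c1C(=O)C=CC2=O
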